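| flask | starting complex | incoming ligand | temperature | remark | time |
|---|---|---|---|---|---|
| cedar | 0.28 M | 0.42 M | 80 °C | the very flask that is asked about, followed so far |  |
| oak | 0.28 M | 0.21 M | 86 °C | run made earlier |  |
| flask | 0.28 M | 0.420 M | 80 °C |  | 2.5 d |

| run | time / h | complex with one exchanged / % | starting complex / % |
|---|---|---|---|
| cedar | 8.00 | 63.0 | 26.4 |
| cedar | 15.0 | 63.5 | 27.7 |
| cedar | 20.0 | 62.1 | 28.7 |
| cedar | 30.0 | 62.2 | 28.2 |
| cedar | 40.0 | 62.1 | 25.9 |
| oak | 0.500 | 37.1 | 59.7 |
| oak | 1.50 | 39.3 | 58.3 |
| oak | 3.00 | 37.9 | 58.0 |
| oak | 4.00 | 38.7 | 56.7 |
| oak | 6.00 | 39.8 | 58.7 |

(each reading ± 1 percentage point)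

- complex with one exchanged, in percent of the starting complex first charged, at 2.5 d
- which option adds most complex with one exchanged ("none" when 2 percentage points or less is all one gets) (green / amber / blue / ochre / none)
- complex with one exchanged present, with what was taken out counted in, in percent of the starting complex first charged, after green
- complex with one exchanged present, with what was taken out counted in, in percent of the starting complex first charged, after amber

- green: change nothing and wait 30 h more
- amber: at 2.5 d add incoming ligand, 100% of the amount charged, then wait 30 h
- blue: at 2.5 d take out 90% of the complex with one exchanged then present, then wait 30 h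
- ochre: at 2.5 d raise the temperature by 25 K, then wait 30 h

- for leaving ligand the idle adduct is counted in
- complex with one exchanged that was removed still counts
- on the list of suspects stand: starting complex + incoming ligand -> leaving ligand + complex with one exchanged; complex with one exchanged + incoming ligand -> leaving ligand + complex with two exchanged; incoming ligand -> decomposed reagent; leaving ligand + incoming ligand <-> idle adduct; incoming ligand <-> dormant form
- additions bring no volume worth counting

1. Cedar is read through one ratio: the pace of first exchange over the pace of decomposition, both drawing on incoming ligand. Free incoming ligand is a factor in both paces and cancels, so the ratio is the amount of starting complex over a constant.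

2. Cedar's readings stay flat from 8.00 h to 40.0 h, averaging 27.4% starting complex and 62.6% complex with one exchanged, which leaves 10.0% complex with two exchanged. The exchanges took 0.231 M of the 0.42 M charged. With free incoming ligand, idle adduct and dormant form taken as empty, 0.189 M remains for decomposition.

3. Summed over a run, decomposition's take equals the constant times ln(charged over left). So cedar reads 0.146 M, the break-even amount: the amount of starting complex at which first exchange and decomposition use incoming ligand equally fast.

4. At the start, cedar's ratio reads 1.92, so first exchange takes 65.8% of the ligand then being used. Falling ligand slows both paces alike. Falling starting complex slows exchange but not decomposition, by a factor of 3.65, and the ratio ends at 0.527.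

5. Cedar's readings are flat, so this reckoning expects 62.6% at 2.5 d, unchanged after green, blue or ochre. Amber's fresh ligand should meet that low ratio and start both exchanges again; the break-even gives no figure for their net.

6. The forecast gives 62.6% (61.6% to 63.6%), 62.6% after green, 60.5% after amber (57% to 65%) and best none: “Green, blue and ochre change nothing, because no ligand is left.”

The flask gives 62.8%, 62.8% after green, 62.6% after amber, and best none.

    starting complex + incoming ligand → leaving ligand + complex with one exchanged (k = 0.210 /M/min, Ea = 82.0 kJ/mol)
    complex with one exchanged + incoming ligand → leaving ligand + complex with two exchanged (k = 0.0389 /M/min, Ea = 82.0 kJ/mol)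
    incoming ligand → decomposed reagent (k = 0.0310 /min, Ea = 95.0 kJ/mol)
    leaving ligand + incoming ligand ⇌ idle adduct, settled at all times (K = 6.80 /M, ΔH = −21.0 kJ/mol)
    incoming ligand ⇌ dormant form (K = 0.550, k = 0.00138 /min, Ea = 120 kJ/mol, ΔH = −52.0 kJ/mol)
    (constants at 80 °C)

In this flask, first exchange uses incoming ligand 1.8 times as fast as decomposition just after the start and 1.2 times at 0.129 h. With the break-even amount read from cedar, that ratio reckons at 0.530 for the 27.6% of starting complex standing in this flask at 60.0 h, when incoming ligand, the limiting reagent, is at 0% of its charge.

The neighbour flask with 0.10 M of incoming ligand starts at the same ratio, but its share falls as starting complex falls, so the break-even amount is set against a mean of about 0.247 M starting complex, which gives about 22.5% complex with one exchanged. Computed, that neighbour holds 21.5%, less than this estimate, beside 77.9% starting complex.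

The runs were generated by integration from invented constants; the scatter is artificial.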